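**Plan**
- Retrosynthesis: the pyranone (ring C) is opened at O1–C2 by adding water, which leaves a 1-(2,6-dihydroxyaryl)-2-methoxy-3-arylpropane-1,3-dione. C4a–C4 and C4–C3 are then cut together, so that C4 becomes carbon monoxide.
- Enabling feature: C4 is a ketone carbon between C4a, whose neighbours C5 and C8a both carry oxygen, and the methoxy-bearing C3. With both oxygens masked alike, ring A is mirror-symmetric, so one symmetrical iodoarene serves and either phenol can later become O1.
- Forward, arene: 1,2,3-trimethoxybenzene → dibromide → resorcinol (borylation, oxidation) → bis(methoxymethyl) ether → iodide by lithiation between the two acetals. Ketone: 4-methoxyphenyl Grignard plus the Weinreb amide of methoxyacetic acid.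
- Rings A and B are present from the start. Palladium joins iodide, CO and ketone enolate into the open C4a–C4–C3–C2 chain, and methanolic acid then frees the phenols and closes ring C last.
- Stereochemistry: the target has no stereocentre. The only centre formed on the way (C3, in the dione and the hemiketal) is racemic and enolisable, and it becomes sp2 when ring C aromatises.

Key step: step 7

Assumption: 1,2,3-trimethoxybenzene, 4-methoxyphenylmagnesium bromide (THF solution), N,2-dimethoxy-N-methylacetamide and carbon monoxide are bought; CO is supplied at about one atmosphere (balloon or two-chamber vessel).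

**Route**

Step 1
Reactants: 1 1,2,3-trimethoxybenzene
Product: 3 1,5-dibromo-2,3,4-trimethoxybenzene, via monobromide 2 (not isolated)
Conditions: NBS (2.2 equiv), MeCN, rt to 50 °C
Reagents that add atoms: N-bromosuccinimide, O=C1CCC(=O)N1Br
Why: Electrophilic aromatic bromination should put the first bromine at C4 (para to one outer methoxy, ortho to the other) and the second at C6 for the same reason, since C5 is activated only by the twisted central methoxy.

Step 2
Reactants: 3 1,5-dibromo-2,3,4-trimethoxybenzene
Product: 5 2,2'-(4,5,6-trimethoxy-1,3-phenylene)bis(4,4,5,5-tetramethyl-1,3,2-dioxaborolane), via bromo boronate 4 (not isolated)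
Conditions: B2pin2 (2.6 equiv), PdCl2(dppf) (6 mol %), KOAc (6 equiv), 1,4-dioxane, 95 °C
Reagents that add atoms: bis(pinacolato)diboron, CC1(C)OB(B2OC(C)(C)C(C)(C)O2)OC1(C)C
Why: Twofold Miyaura borylation (zerovalent palladium inserts into each C–Br bond, acetate-assisted transmetalation from the diboron, C–B reductive elimination) is well established for ortho-methoxy aryl bromides.

Step 3
Reactants: 5 2,2'-(4,5,6-trimethoxy-1,3-phenylene)bis(4,4,5,5-tetramethyl-1,3,2-dioxaborolane)
Product: 7 4,5,6-trimethoxybenzene-1,3-diol, via hydroxy boronate 6 (not isolated)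
Conditions: H2O2 (30% aq, 2.4 equiv), NaOH (1 M aq, 2.2 equiv), THF, 0 °C, N2; Na2S2O3, then pH 5
Reagents that add atoms: hydrogen peroxide, OO
Why: Peroxide oxidation of arylboronates (hydroperoxide adds to boron and the aryl group shifts from B to O at the same carbon) should place both hydroxyls where the bromines stood; the oxidant is kept cold and near stoichiometric under nitrogen because the product is an electron-rich resorcinol.

Step 4
Reactants: 7 4,5,6-trimethoxybenzene-1,3-diol
Product: 9 1,2,3-trimethoxy-4,6-bis(methoxymethoxy)benzene, via mono-acetal phenol 8 (not isolated)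
Conditions: MOMCl (3 equiv), i-Pr2NEt (4 equiv), CH2Cl2, 0 °C to rt
Reagents that add atoms: chloromethyl methyl ether, COCCl
Why: O-Alkylation of both phenols by the reactive alpha-chloro ether (Williamson type) should give the bis-acetal, which withstands the organolithium and amide bases ahead and is removed by acid at the end.

Step 5
Reactants: 9 1,2,3-trimethoxy-4,6-bis(methoxymethoxy)benzene
Product: 11 2-iodo-4,5,6-trimethoxy-1,3-bis(methoxymethoxy)benzene, via aryllithium 10 (not isolated)
Conditions: n-BuLi (1.2 equiv), THF, 0 °C; ICH2CH2I (1.3 equiv), −78 °C to rt; dark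
Reagents that add atoms: 1,2-diiodoethane, ICCI
Why: Directed ortho-metalation can occur only at the single ring hydrogen, which lies between two lithium-coordinating OCH2OCH3 groups, and 1,2-diiodoethane should transfer iodine to the aryllithium with loss of ethene.

Step 6
Reactants: 12 4-methoxyphenylmagnesium bromide; 13 N,2-dimethoxy-N-methylacetamide
Product: 15 2-methoxy-1-(4-methoxyphenyl)ethanone, via magnesium hemiaminal 14 (not isolated)
Conditions: 12 (1.2 equiv), THF, 0 °C to rt; 1 M HCl (aq)
Reagents that add atoms: none
Why: Weinreb ketone synthesis: the Grignard reagent adds once and the five-membered magnesium chelate should persist until the acidic quench, so no tertiary alcohol forms.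

Step 7
Reactants: 11 2-iodo-4,5,6-trimethoxy-1,3-bis(methoxymethoxy)benzene; 15 2-methoxy-1-(4-methoxyphenyl)ethanone; 16 carbon monoxide
Product: 19 1-[3,4,5-trimethoxy-2,6-bis(methoxymethoxy)phenyl]-2-methoxy-3-(4-methoxyphenyl)propane-1,3-dione (racemic), via sodium enolate 17 (not isolated), via sodium diketonate 18 (not isolated)
Conditions: 15 (2.2 equiv), NaN(SiMe3)2 (2.1 equiv), THF, rt; then 11, Pd(dba)2 (5 mol %), 1,3-bis(diphenylphosphino)propane (6 mol %), CO (1 atm), 1,4-dioxane, 80 °C; AcOH quench
Reagents that add atoms: none
Why: Zerovalent palladium should insert into the carbon–iodine bond of 11, CO then inserts to give an aroylpalladium in which the metal sits one atom further from the two flanking acetals, enolate 17 replaces iodide on palladium and C–C reductive elimination completes C4a–C4 and C4–C3, after which a second equivalent of 17 deprotonates the dione to the stabilised diketonate 18 and so removes it from further reaction. The closest known reaction is the palladium-catalysed carbonylative alpha-arylation of propiophenone-type ketones with aryl iodides at about one atmosphere of CO, which gives 1,3-diketones. No ring is closed. The one new stereocentre (C2 of the dione, the future C3) is formed racemic, is enolisable and becomes sp2 in step 8, so no control element is needed. The step needs CO uptake to outrun direct alpha-arylation and C-acylation to outrun O-acylation: the two ortho OCH2OCH3 groups slow direct aryl–enolate reductive elimination and thereby favour insertion, the fully substituted ring of 11 has no ortho hydrogen from which the base could generate an aryne, and 15 has a single enolisable carbon, the methoxy-bearing CH2 that becomes C3.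

Step 8
Reactants: 19 1-[3,4,5-trimethoxy-2,6-bis(methoxymethoxy)phenyl]-2-methoxy-3-(4-methoxyphenyl)propane-1,3-dione
Product: 22 5-hydroxyauranetin (5-hydroxy-3,6,7,8-tetramethoxy-2-(4-methoxyphenyl)-4H-chromen-4-one), via free bisphenol dione 20 (not isolated), via cyclic hemiketal 21 (not isolated)
Conditions: HCl (3 M in MeOH), 60 °C
Reagents that add atoms: none
Why: Acid-catalysed acetal solvolysis should release both phenols, either of which (they are equivalent) adds 6-exo-trig to the 4-methoxybenzoyl carbonyl, and the hemiketal dehydrates as in the classical cyclodehydration of 1-(2-hydroxyaryl)-1,3-diones to flavones, the unused phenol ending as the hydrogen-bonded 5-OH.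

**Compound list**
1 | 1,2,3-trimethoxybenzene | COc1cccc(OC)c1OC | starting material
2 | 1-bromo-2,3,4-trimethoxybenzene (monobromide, not isolated) | COc1ccc(Br)c(OC)c1OC | intermediate
3 | 1,5-dibromo-2,3,4-trimethoxybenzene | COc1c(Br)cc(Br)c(OC)c1OC | intermediate
4 | 2-(5-bromo-2,3,4-trimethoxyphenyl)-4,4,5,5-tetramethyl-1,3,2-dioxaborolane (bromo boronate, not isolated) | COc1c(Br)cc(B2OC(C)(C)C(C)(C)O2)c(OC)c1OC | intermediate
5 | 2,2'-(4,5,6-trimethoxy-1,3-phenylene)bis(4,4,5,5-tetramethyl-1,3,2-dioxaborolane) | COc1c(B2OC(C)(C)C(C)(C)O2)cc(B2OC(C)(C)C(C)(C)O2)c(OC)c1OC | intermediate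
6 | 2,3,4-trimethoxy-5-(4,4,5,5-tetramethyl-1,3,2-dioxaborolan-2-yl)phenol (hydroxy boronate, not isolated) | COc1c(O)cc(B2OC(C)(C)C(C)(C)O2)c(OC)c1OC | intermediate
7 | 4,5,6-trimethoxybenzene-1,3-diol | COc1c(O)cc(O)c(OC)c1OC | intermediate
8 | 2,3,4-trimethoxy-5-(methoxymethoxy)phenol (mono-acetal phenol, not isolated) | COCOc1cc(O)c(OC)c(OC)c1OC | intermediate
9 | 1,2,3-trimethoxy-4,6-bis(methoxymethoxy)benzene | COCOc1cc(OCOC)c(OC)c(OC)c1OC | intermediate
10 | [3,4,5-trimethoxy-2,6-bis(methoxymethoxy)phenyl]lithium (not isolated) | [Li]c1c(OCOC)c(OC)c(OC)c(OC)c1OCOC | intermediate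
11 | 2-iodo-4,5,6-trimethoxy-1,3-bis(methoxymethoxy)benzene | COCOc1c(I)c(OCOC)c(OC)c(OC)c1OC | intermediate
12 | 4-methoxyphenylmagnesium bromide | COc1ccc([Mg]Br)cc1 | starting material
13 | N,2-dimethoxy-N-methylacetamide | COCC(=O)N(C)OC | starting material
14 | bromomagnesium 2-methoxy-1-[methoxy(methyl)amino]-1-(4-methoxyphenyl)ethan-1-olate (magnesium hemiaminal, not isolated) | COCC(O[Mg]Br)(N(C)OC)c1ccc(OC)cc1 | intermediate
15 | 2-methoxy-1-(4-methoxyphenyl)ethanone | COCC(=O)c1ccc(OC)cc1 | intermediate
16 | carbon monoxide | [C-]#[O+] | starting material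
17 | sodium (Z)-2-methoxy-1-(4-methoxyphenyl)ethen-1-olate (not isolated) | CO/C=C(\[O-])c1ccc(OC)cc1.[Na+] | intermediate
18 | sodium enolate of dione 19 (sodium diketonate, not isolated) | COCOc1c(C(=O)C(OC)=C([O-])c2ccc(OC)cc2)c(OCOC)c(OC)c(OC)c1OC.[Na+] | intermediate
19 | 1-[3,4,5-trimethoxy-2,6-bis(methoxymethoxy)phenyl]-2-methoxy-3-(4-methoxyphenyl)propane-1,3-dione (racemic) | COCOc1c(C(=O)C(OC)C(=O)c2ccc(OC)cc2)c(OCOC)c(OC)c(OC)c1OC | intermediate
20 | 1-(2,6-dihydroxy-3,4,5-trimethoxyphenyl)-2-methoxy-3-(4-methoxyphenyl)propane-1,3-dione (racemic, not isolated) | COc1ccc(C(=O)C(OC)C(=O)c2c(O)c(OC)c(OC)c(OC)c2O)cc1 | intermediate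
21 | 2,5-dihydroxy-3,6,7,8-tetramethoxy-2-(4-methoxyphenyl)-2,3-dihydro-4H-chromen-4-one (racemic diastereomer mixture, not isolated) | COc1ccc(C2(O)Oc3c(OC)c(OC)c(OC)c(O)c3C(=O)C2OC)cc1 | intermediate
22 | 5-hydroxyauranetin, 5-hydroxy-3,6,7,8-tetramethoxy-2-(4-methoxyphenyl)-4H-chromen-4-one (achiral) | COc1ccc(-c2oc3c(OC)c(OC)c(OC)c(O)c3c(=O)c2OC)cc1 | target

**Count**
Total steps: 8. Longest linear sequence: 7 (steps 1 to 5, then 7 and 8); the ketone branch is step 6.

**Steps most likely to fail, with fallbacks**

The greatest risk lies in step 7. Oxidative addition at the doubly flanked carbon–iodine bond may be slow, the arylpalladium may be reduced or may couple with the enolate before taking up CO, and the catalyst may rest as carbonyl complexes. The fallback makes the same two bonds in separate, stoichiometric operations. It sets out from 9, which is lithiated to 10 as in step 5. Quenching with dry CO2 and acidifying to pH 4 should give 3,4,5-trimethoxy-2,6-bis(methoxymethoxy)benzoic acid F1. 1-Chloro-N,N,2-trimethylprop-1-en-1-amine in CH2Cl2 at 0 °C should convert it under neutral, acetal-safe conditions into 3,4,5-trimethoxy-2,6-bis(methoxymethoxy)benzoyl chloride F2. This is added at −78 °C to lithium (Z)-2-methoxy-1-(4-methoxyphenyl)ethen-1-olate F3, prepared from 15 (2.2 equiv) and LiN(SiMe3)2 (2.1 equiv) in THF. C-Acylation of the lithium enolate by the planar, highly electrophilic aroyl chloride followed by an acetic acid quench rejoins the route at 19.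

Second is step 2. The second borylation may stall, and protodebromination at palladium may compete on this electron-rich dibromide whose bromines each sit next to a methoxy group. The fallback avoids palladium. It sets out from 3: twofold bromine–lithium exchange with t-BuLi (4.2 equiv) in THF at −78 °C should give (4,5,6-trimethoxy-1,3-phenylene)dilithium F4, each lithium being stabilised by its neighbouring methoxy group. Trapping with 2-isopropoxy-4,4,5,5-tetramethyl-1,3,2-dioxaborolane rejoins the route at 5.

Third is step 8. In hot methanolic acid the non-enolised 2-methoxy-1,3-dione may be cleaved by methanol (retro-Claisen fragmentation) before the phenols are free, or the sequence may stop at the hemiketal. The fallback changes the phenol protection so that the phenols are freed under neutral, non-nucleophilic conditions and the dehydration is run separately. It sets out from 7: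
- Benzyl bromide and K2CO3 in DMF should give 1,5-bis(benzyloxy)-2,3,4-trimethoxybenzene F5.
- N-Iodosuccinimide in MeCN should iodinate the only free, strongly activated ring carbon to give 1,3-bis(benzyloxy)-2-iodo-4,5,6-trimethoxybenzene F6.
- Carbonylative coupling with 16 and enolate 17 under the conditions of step 7 should give 1-[2,6-bis(benzyloxy)-3,4,5-trimethoxyphenyl]-2-methoxy-3-(4-methoxyphenyl)propane-1,3-dione F7.
- Hydrogenolysis (H2, 1 atm, Pd/C, EtOAc, rt) rejoins the route at 20, which should close to 21. TsOH in toluene at 80 °C then dehydrates 21 to 22.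

**Further compounds**
F1 | step 7 | 3,4,5-trimethoxy-2,6-bis(methoxymethoxy)benzoic acid | COCOc1c(C(=O)O)c(OCOC)c(OC)c(OC)c1OC
F2 | step 7 | 3,4,5-trimethoxy-2,6-bis(methoxymethoxy)benzoyl chloride | COCOc1c(C(=O)Cl)c(OCOC)c(OC)c(OC)c1OC
F3 | step 7 | lithium (Z)-2-methoxy-1-(4-methoxyphenyl)ethen-1-olate | CO/C=C(\[O-])c1ccc(OC)cc1.[Li+]
F4 | step 2 | (4,5,6-trimethoxy-1,3-phenylene)dilithium | [Li]c1cc([Li])c(OC)c(OC)c1OC
F5 | step 8 | 1,5-bis(benzyloxy)-2,3,4-trimethoxybenzene | COc1c(OCc2ccccc2)cc(OCc2ccccc2)c(OC)c1OC
F6 | step 8 | 1,3-bis(benzyloxy)-2-iodo-4,5,6-trimethoxybenzene | COc1c(OCc2ccccc2)c(I)c(OCc2ccccc2)c(OC)c1OC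
F7 | step 8 | 1-[2,6-bis(benzyloxy)-3,4,5-trimethoxyphenyl]-2-methoxy-3-(4-methoxyphenyl)propane-1,3-dione (racemic) | COc1ccc(C(=O)C(OC)C(=O)c2c(OCc3ccccc3)c(OC)c(OC)c(OC)c2OCc2ccccc2)cc1
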